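**Plan**

- Numbering: ring C1(=O)–C2=C3–C4H2–C5(OH)–C6H2, side chain C1′H2–C2′(=O)–C17 (Z,Z)-dienyl. The enabling feature is the aldol pattern C5(OH)–C1′H2–C2′=O at a fully substituted ring carbon: joining the C5 oxygen to a nitrogen on C2′ turns it into a spiro-2-isoxazoline at C5.
- Retrosynthesis: the C1 ketone goes back to a carbinol and the β-hydroxy ketone to the isoxazoline. C1′–C2′ and C5–O are then cut together ([3+2]) into a linoleyl nitrile oxide and (R)-5-methylidenecyclohex-2-en-1-ol. The dienol is cut at C2=C3 (metathesis), C1–C6 (allylzinc + acrolein) and C3–C4 (vinyl Grignard + allylic chloride).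
- Forward: the carbocycle closes first by ring-closing metathesis, and the chain is joined as the isoxazoline ring closes on the exocyclic methylene. The heterocycle is then opened reductively and C1 is oxidised last, so the β-hydroxy enone appears only in the final, mild step.
- Stereochemistry: the C1 carbinol comes from a lipase resolution and passes its configuration to C5 by magnesium-alkoxide delivery of the dipole oxygen (cis), after which C1 is oxidised away. Both Z alkenes come unchanged from linoleyl alcohol.

Key step: step 8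

Assumption: the lipase is taken to show its usual preference for secondary alcohols, with vinyl as the smaller and the branched CH2 chain as the larger group, so that the (S)-enantiomer of the racemic trienol is acetylated and the (R)-enantiomer is left.

**Route**

Step 1
Reactants: 1 3-chloro-2-(chloromethyl)prop-1-ene; 2 vinylmagnesium bromide
Product: 3 2-(chloromethyl)penta-1,4-diene
Conditions: CuI (5 mol%), THF, −20 °C to 0 °C; 2 added slowly to 1 (3 equiv); fractional distillation
Reagents that add atoms: none
Why: Copper-catalysed allylic substitution of a Grignard reagent on an allylic chloride, in which SN2 and SN2′ attack give the same product because the electrophile is symmetric, while the excess of 1 should keep the second chloride from reacting.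

Step 2
Reactants: 3 2-(chloromethyl)penta-1,4-diene; 4 acrolein
Product: 6 rac-5-methylideneocta-1,7-dien-3-ol, via (2-methylidenepent-4-en-1-yl)zinc chloride 5 (not isolated)
Conditions: Zn dust, THF/sat. aq. NH4Cl, 0 °C to rt
Reagents that add atoms: none
Why: Aqueous zinc Barbier allylation, in which the allylzinc adds 1,2 to the enal through a six-membered transition state (allylic transposition is degenerate for this 2-substituted allyl unit) and the new carbinol centre is formed racemic.

Step 3
Reactants: 6 rac-5-methylideneocta-1,7-dien-3-ol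
Product: 7 (R)-5-methylideneocta-1,7-dien-3-ol
Conditions: immobilised Candida antarctica lipase B, vinyl acetate, hexane, 30 °C, run slightly past half conversion; chromatography
Reagents that add atoms: none
Why: Lipase-catalysed kinetic resolution by irreversible transesterification, in which the enzyme should acetylate the (S)-alcohol and leave 7, whose enantiomeric purity can be raised by pushing the conversion, so that the carbinol centre (later ring C1) is fixed here.

Step 4
Reactants: 7 (R)-5-methylideneocta-1,7-dien-3-ol
Product: 8 (R)-5-methylidenecyclohex-2-en-1-ol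
Conditions: second-generation Grubbs catalyst RuCl2(=CHPh)(H2IMes)(PCy3) (2 mol%), 1,4-benzoquinone (10 mol%), CH2Cl2 (0.02 M), 40 °C
Reagents that add atoms: none
Why: Ring-closing metathesis of the two monosubstituted alkenes should close the six-membered ring with loss of ethene, since the 1,1-disubstituted alkene cannot close a ring of reasonable size, the carbinol centre is not touched and benzoquinone suppresses hydride-induced alkene migration.

Step 5
Reactants: 9 linoleyl alcohol, (9Z,12Z)-octadeca-9,12-dien-1-ol
Product: 10 (9Z,12Z)-octadeca-9,12-dienal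
Conditions: TEMPO (10 mol%), PhI(OAc)2 (1.1 equiv), CH2Cl2, rt
Reagents that add atoms: none
Why: Oxoammonium-mediated (TEMPO) oxidation of a primary alcohol stops at the aldehyde and should leave the skipped (Z,Z)-diene untouched.

Step 6
Reactants: 10 (9Z,12Z)-octadeca-9,12-dienal
Product: 11 (9Z,12Z)-octadeca-9,12-dienal oxime (mixture of C=N isomers)
Conditions: NH2OH (50% in water, 1.5 equiv), EtOH, rt
Reagents that add atoms: hydroxylamine, NO
Why: Oxime formation by condensation of an aldehyde with hydroxylamine is fast and neutral, and the C=N geometry does not matter because both isomers are chlorinated in the next step.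

Step 7
Reactants: 11 (9Z,12Z)-octadeca-9,12-dienal oxime
Product: 12 (9Z,12Z)-N-hydroxyoctadeca-9,12-dienimidoyl chloride
Conditions: N-chlorosuccinimide (1.05 equiv), DMF, 0 °C to rt, dark; extractive work-up, used crude
Reagents that add atoms: N-chlorosuccinimide, O=C1CCC(=O)N1Cl
Why: Electrophilic C-chlorination of an aldoxime gives the hydroximoyl chloride, and the mild N-chloro reagent should not attack the isolated cis-alkenes.

Step 8
Reactants: 8 (R)-5-methylidenecyclohex-2-en-1-ol; 12 (9Z,12Z)-N-hydroxyoctadeca-9,12-dienimidoyl chloride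
Product: 15 (5S,7R)-3-[(8Z,11Z)-heptadeca-8,11-dien-1-yl]-1-oxa-2-azaspiro[4.5]deca-2,8-dien-7-ol, via bromomagnesium (1R)-5-methylidenecyclohex-2-en-1-olate 13 (not isolated), via (9Z,12Z)-octadeca-9,12-dienenitrile oxide 14 (not isolated)
Conditions: 8, i-PrOH (3.3 equiv), EtMgBr (3.0 equiv), CH2Cl2, 0 °C; then 12 (1.5 equiv) in CH2Cl2 by syringe pump, 0 °C to rt; aq. NH4Cl
Reagents that add atoms: none
Why: Bromomagnesium isopropoxide removes HCl from 12 to release nitrile oxide 14, whose oxygen binds the magnesium of alkoxide 13, and a concerted Huisgen [3+2] cycloaddition then joins the dipole oxygen to C5 and the dipole carbon to the exocyclic CH2 (the C5–O and C1′–C2′ bonds). The closest known reaction type is the magnesium-alkoxide-directed nitrile oxide cycloaddition to allylic and homoallylic alcohols. The isoxazoline ring closes in this single intermolecular step as a spiro-annulation on the exocyclic alkene, both bonds forming suprafacially and the oxygen going to the more substituted carbon as is normal for 1,1-disubstituted alkenes. The only new stereocentre, C5, is controlled by the C1 alkoxide: with the C1–O bond pseudoaxial, magnesium bridges the alkoxide and the dipole oxygen in a six-membered chelate (Mg, O, C1, C6, C5, O) and delivers the oxygen to the face cis to the hydroxyl, which should give the (5S,7R) adduct. The step needs face selectivity (from this chelate in a non-coordinating solvent), site selectivity for the exocyclic methylene over the ring alkene and the two chain alkenes (cis-1,2-disubstituted alkenes, cyclohexenes in particular, are poor dipolarophiles) and suppression of furoxan formation (slow addition of 12).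

Step 9
Reactants: 15 (5S,7R)-3-[(8Z,11Z)-heptadeca-8,11-dien-1-yl]-1-oxa-2-azaspiro[4.5]deca-2,8-dien-7-ol
Product: 17 (10Z,13Z)-1-[(1R,5R)-1,5-dihydroxycyclohex-3-en-1-yl]nonadeca-10,13-dien-2-one, via (10Z,13Z)-1-[(1S,5R)-1,5-dihydroxycyclohex-3-en-1-yl]nonadeca-10,13-dien-2-imine 16 (not isolated)
Conditions: Mo(CO)6 (1.2 equiv), MeCN/H2O (15:1), 80 °C; then silica gel, air, filtration
Reagents that add atoms: water, O
Why: Reductive N–O cleavage of a 2-isoxazoline by zerovalent molybdenum gives the β-hydroxy imine, which water hydrolyses to the β-hydroxy ketone, and since no bond to either stereocentre is broken both are kept (the descriptor at the tertiary carbon changes only through the priority rules).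

Step 10
Reactants: 17 (10Z,13Z)-1-[(1R,5R)-1,5-dihydroxycyclohex-3-en-1-yl]nonadeca-10,13-dien-2-one
Product: 18 (S)-5-hydroxy-5-[(10Z,13Z)-2-oxononadeca-10,13-dien-1-yl]cyclohex-2-en-1-one (CNP0252404.1)
Conditions: activated MnO2 (20 equiv), CH2Cl2, rt; filtration through Celite, chromatography on neutral silica
Reagents that add atoms: none
Why: Heterogeneous MnO2 oxidation of an allylic alcohol gives the enone under neutral conditions, the tertiary hydroxyl cannot be oxidised, the C5 centre is untouched, and the base-free medium should avoid dehydration of the β-hydroxy enone.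

**Compound list**

1 | 3-chloro-2-(chloromethyl)prop-1-ene | C=C(CCl)CCl | starting material
2 | vinylmagnesium bromide | C=C[Mg]Br | starting material
3 | 2-(chloromethyl)penta-1,4-diene | C=CCC(=C)CCl | intermediate
4 | acrolein (prop-2-enal) | C=CC=O | starting material
5 | (2-methylidenepent-4-en-1-yl)zinc chloride | C=CCC(=C)C[Zn]Cl | intermediate
6 | rac-5-methylideneocta-1,7-dien-3-ol | C=CC(O)CC(=C)CC=C | intermediate
7 | (R)-5-methylideneocta-1,7-dien-3-ol | C=C[C@H](O)CC(=C)CC=C | intermediate
8 | (R)-5-methylidenecyclohex-2-en-1-ol | C=C1CC=C[C@H](O)C1 | intermediate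
9 | linoleyl alcohol, (9Z,12Z)-octadeca-9,12-dien-1-ol | CCCCC/C=C\C/C=C\CCCCCCCCO | starting material
10 | (9Z,12Z)-octadeca-9,12-dienal | CCCCC/C=C\C/C=C\CCCCCCCC=O | intermediate
11 | (9Z,12Z)-octadeca-9,12-dienal oxime (C=N isomers) | CCCCC/C=C\C/C=C\CCCCCCCC=NO | intermediate
12 | (9Z,12Z)-N-hydroxyoctadeca-9,12-dienimidoyl chloride | CCCCC/C=C\C/C=C\CCCCCCCC(Cl)=NO | intermediate
13 | bromomagnesium (1R)-5-methylidenecyclohex-2-en-1-olate | C=C1CC=C[C@H](O[Mg]Br)C1 | intermediate
14 | (9Z,12Z)-octadeca-9,12-dienenitrile oxide | CCCCC/C=C\C/C=C\CCCCCCCC#[N+][O-] | intermediate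
15 | (5S,7R)-3-[(8Z,11Z)-heptadeca-8,11-dien-1-yl]-1-oxa-2-azaspiro[4.5]deca-2,8-dien-7-ol (ring oxygen cis to the hydroxyl) | CCCCC/C=C\C/C=C\CCCCCCCC1=NO[C@]2(C1)CC=C[C@H](O)C2 | intermediate
16 | (10Z,13Z)-1-[(1S,5R)-1,5-dihydroxycyclohex-3-en-1-yl]nonadeca-10,13-dien-2-imine | CCCCC/C=C\C/C=C\CCCCCCCC(=N)C[C@@]1(O)CC=C[C@H](O)C1 | intermediate
17 | (10Z,13Z)-1-[(1R,5R)-1,5-dihydroxycyclohex-3-en-1-yl]nonadeca-10,13-dien-2-one (hydroxyls cis) | CCCCC/C=C\C/C=C\CCCCCCCC(=O)C[C@@]1(O)CC=C[C@H](O)C1 | intermediate
18 | (S)-5-hydroxy-5-[(10Z,13Z)-2-oxononadeca-10,13-dien-1-yl]cyclohex-2-en-1-one | CCCCC/C=C\C/C=C\CCCCCCCC(=O)C[C@@]1(O)CC=CC(=O)C1 | target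

**Count and risks**

Total step count: 10. Longest linear sequence: 7 steps (steps 1–4, then 8–10); the chain branch (steps 5–7) joins at step 8.

Steps most likely to fail:

Step 8. The dipole oxygen may be delivered to the wrong face of the exocyclic alkene or to the ring alkene, which is allylic to the alkoxide, and the aliphatic nitrile oxide may dimerise before it is trapped. The fallback leaves the cycloaddition and builds the same carbinol by ionic chemistry; it sets out from 8 and from aldehyde 10 and comes back at 17. Alcohol 8 is converted (n-BuLi, Boc2O, THF) into tert-butyl [(1R)-5-methylidenecyclohex-2-en-1-yl] carbonate F1. IBr in toluene at −80 °C should close the bridged iodocarbonate (1R,5R)-1-(iodomethyl)-2,4-dioxabicyclo[3.3.1]non-6-en-3-one F2, in which the new C5–O bond can only lie cis to the C1 oxygen. K2CO3 in methanol then gives the spiro-epoxide (3R,5R)-1-oxaspiro[2.5]oct-6-en-5-ol F3. In parallel, aldehyde 10 is turned (propane-1,3-dithiol, BF3·OEt2, CH2Cl2, 0 °C) into 2-[(8Z,11Z)-heptadeca-8,11-dien-1-yl]-1,3-dithiane F4. Its anion 2-lithio-2-[(8Z,11Z)-heptadeca-8,11-dien-1-yl]-1,3-dithiane F5 (n-BuLi, THF/DMPU, in excess to allow for the free hydroxyl) should open F3 at the epoxide CH2 to give (1R,3R)-1-({2-[(8Z,11Z)-heptadeca-8,11-dien-1-yl]-1,3-dithian-2-yl}methyl)cyclohex-4-ene-1,3-diol F6. MeI and CaCO3 in aqueous MeCN unmask the ketone and give 17.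

Step 10. The β-hydroxy enone may lose water on the oxidant surface and aromatise to a phenol, or the cyclic allylic alcohol may be oxidised too slowly. The fallback reverses the order of the last two operations; it sets out from 15 and comes back at 18. Alcohol 15 is oxidised with Dess–Martin periodinane and NaHCO3 in CH2Cl2 to (5S)-3-[(8Z,11Z)-heptadeca-8,11-dien-1-yl]-1-oxa-2-azaspiro[4.5]deca-2,8-dien-7-one F7, with the tertiary oxygen still tied up in the heterocycle. Mo(CO)6 in wet MeCN then cleaves the N–O bond and, through (5S)-5-hydroxy-5-[(10Z,13Z)-2-iminononadeca-10,13-dien-1-yl]cyclohex-2-en-1-one F8, releases 18 in an oxidant-free, neutral medium.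

Step 4. Ruthenium hydride species may move the skipped double bonds into conjugation (and on towards aromatic products) or isomerise the free allylic alcohol to a ketone, and the small product may be lost on concentration. The fallback masks the hydroxyl before ring closure; it sets out from 7 and comes back at 8. TBSCl and imidazole in DMF give tert-butyl(dimethyl){[(3R)-5-methylideneocta-1,7-dien-3-yl]oxy}silane F9. Ring-closing metathesis with the same catalyst gives the less volatile tert-butyl(dimethyl){[(1R)-5-methylidenecyclohex-2-en-1-yl]oxy}silane F10, and TBAF in THF returns 8.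

Further compounds
F1 | step 8 | tert-butyl [(1R)-5-methylidenecyclohex-2-en-1-yl] carbonate | C=C1CC=C[C@H](OC(=O)OC(C)(C)C)C1
F2 | step 8 | (1R,5R)-1-(iodomethyl)-2,4-dioxabicyclo[3.3.1]non-6-en-3-one | O=C1O[C@]2(CI)CC=C[C@H](O1)C2
F3 | step 8 | (3R,5R)-1-oxaspiro[2.5]oct-6-en-5-ol | C1O[C@@]12CC=C[C@H](O)C2
F4 | step 8 | 2-[(8Z,11Z)-heptadeca-8,11-dien-1-yl]-1,3-dithiane | CCCCC/C=C\C/C=C\CCCCCCCC1SCCCS1
F5 | step 8 | 2-lithio-2-[(8Z,11Z)-heptadeca-8,11-dien-1-yl]-1,3-dithiane | CCCCC/C=C\C/C=C\CCCCCCCC1([Li])SCCCS1
F6 | step 8 | (1R,3R)-1-({2-[(8Z,11Z)-heptadeca-8,11-dien-1-yl]-1,3-dithian-2-yl}methyl)cyclohex-4-ene-1,3-diol | CCCCC/C=C\C/C=C\CCCCCCCC1(C[C@@]2(O)CC=C[C@H](O)C2)SCCCS1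
F7 | step 10 | (5S)-3-[(8Z,11Z)-heptadeca-8,11-dien-1-yl]-1-oxa-2-azaspiro[4.5]deca-2,8-dien-7-one | CCCCC/C=C\C/C=C\CCCCCCCC1=NO[C@]2(C1)CC=CC(=O)C2
F8 | step 10 | (5S)-5-hydroxy-5-[(10Z,13Z)-2-iminononadeca-10,13-dien-1-yl]cyclohex-2-en-1-one | CCCCC/C=C\C/C=C\CCCCCCCC(=N)C[C@@]1(O)CC=CC(=O)C1
F9 | step 4 | tert-butyl(dimethyl){[(3R)-5-methylideneocta-1,7-dien-3-yl]oxy}silane | C=C[C@H](O[Si](C)(C)C(C)(C)C)CC(=C)CC=C
F10 | step 4 | tert-butyl(dimethyl){[(1R)-5-methylidenecyclohex-2-en-1-yl]oxy}silane | C=C1CC=C[C@H](O[Si](C)(C)C(C)(C)C)C1
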